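The east flask gets 15.0 times the starting material of the north-west flask and the same partner, yet each target costs two partners, one for the capture that makes intermediate B and one for the finishing that turns intermediate B into target.

    starting material ⇌ intermediate A (K1 = 29, k1 = 0.0025 s⁻¹)
    starting material + partner → intermediate B (k2 = 0.018 M⁻¹ s⁻¹)
    starting material + partner → side product A (k3 = 6.1 × 10⁻⁴ M⁻¹ s⁻¹)
    partner + intermediate B → target (k4 = 0.011 M⁻¹ s⁻¹)
    intermediate B → intermediate C (k5 = 3.5 × 10⁻⁴ s⁻¹)
    partner + intermediate C → side product B (k6 = 0.0017 M⁻¹ s⁻¹)
    partner + protic impurity → quenched reagent (k7 = 0.058 M⁻¹ s⁻¹)

in all of them: partner 0.210 M; protic impurity 4.00 mM; time 12 h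
- north-west: starting material 0.10 M
- north: starting material 0.20 M
- west: starting material 0.40 M
- north-east: starting material 0.80 M
- east: starting material 1.5 M

- [target] at the end for north-west, north, west, north-east, east, in this order
- how the row runs (falls, then rises / rises, then falls / hardly changes / falls all the way / rises all the way)

- "hardly changes" means that all values lie within two and a half points (for a concentration: within two and a half percent of the largest)
- run time (north-west): 12 h

Two ceilings stand before any rate is used. The partner charge allows 0.105 M of target, and the target can't exceed the starting material charged, which is 0.10 M in the north-west flask.

The rates matter at high charge, where partner is the limiting reagent, 0.210 M against 1.5 M in the east flask. There, capture uses each partner at 0.0270 s⁻¹, ten times the 0.0025 s⁻¹ at which starting material leaves for intermediate A, so starting material stays near its charge during the capture. Finishing uses each partner at no more than 0.00231 s⁻¹, so capture wins the race in the east flask. Intermediate B also stays where it is made, since its drift to intermediate C at 3.5 × 10⁻⁴ s⁻¹ is far slower than capture, and side product A takes hardly any of the capturing flow.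

Now divide the finishing rate by the capture rate. Time drops out and partner cancels, leaving target gained per partner captured as the finishing constant times intermediate B, over the capture constant times starting material. Intermediate B equals the partner captured so far, so summing this ratio as partner falls from its charge to nothing gives half the square of the partner charge. The target is therefore the race constant divided by the starting charge, where the race constant is half the finishing constant times the squared partner charge, over the capture constant: 0.0135 M^2.

This gives 0.00898 M for the east flask and 0.0168 M for the north-east flask. The race law can't serve the north-west flask, where capture uses each partner at 0.00180 s⁻¹, slower than the 0.0025 s⁻¹ of the isomerisation. Seen from the starting material, though, capture at the start of any of these flasks goes at 0.00378 s⁻¹ against that 0.0025 s⁻¹, so capture takes a share of 60.2% of the starting material at the start, with partner as charged. This estimate leaves out the return from intermediate A, at 8.62 × 10⁻⁵ s⁻¹. The share of the charge rises along the row and the race law falls, and taking the lower of the two lines gives 0.0602 M for the north-west flask, 0.0674 M for the north flask and 0.0337 M for the west flask. With the two values above, the row reckoned here runs rises, then falls.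

The forecast gives 0.062 M, 0.071 M, 0.051 M, 0.02 M and 0.0097 M, running rises, then falls, on the words “Each target uses two partners”, and its east value is higher than the one reckoned here.

The flasks end at 0.0629 M, 0.0714 M, 0.0476 M, 0.0199 M and 0.00936 M, and the row runs rises, then falls. In the east flask, partner stands at 0% of its charge after 12.0 h, and intermediate A holds 83.8% of the starting material charged. Target times starting charge, set against the race constant of 0.0135 M^2, is 0.0140 M^2 in the east flask and 0.0159 M^2 in the north-east flask.

The constants stand for no real mixture; the run is a simulation.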